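**Plan**

- Retrosynthesis (germacrane locants C1–C15): the ten-membered carbocycle is cut at C3–C4, an intramolecular Nozaki–Hiyama–Kishi addition of a (Z)-C4 alkenyl iodide to a C3 aldehyde, placed last so that it gives the target itself.
- The open chain is then cut at C4=C5 (iodo-Wittig), at C7–C8 (conjugate addition of a C8 dithiane anion to a C6-chiral butenolide, the enolate trapped as a masked C11=C13 methylene) and at C8–C9 (dithiane alkylation).
- Forward: side chain 7 (C8–C3) and butenolide 9 are joined, so the lactone ring is present from the start; C8 is reduced and acylated, C5 becomes the Z iodoalkene, the methylene is unmasked, the C1–C10 oxirane is made, and the macrocycle closes last.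
- Stereochemistry: C6 from (S)-5-(hydroxymethyl)furanone; C7 by addition anti to the C6 substituent; C8 by CBS reduction; C1/C10 by Shi epoxidation; 1(10)E from SeO2 oxidation, 4Z from Stork–Zhao olefination; C3 in the ring closure (1,3-anti to the C1 oxygen).
- What makes the closure possible: the trans-fused γ-lactone (O, C6, C7, C11, C12) carries both arms on adjacent carbons, the Z C4=C5 bond turns C4 back toward the chain, and the trans C1–C10 oxirane bends the C9–C2 segment, so C3 and C4 can meet in a ten-membered ring.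

Key step: step 17

Remark: C-numbers are the germacrane locants of the target and are used for all intermediates. The Mannich base 12 is drawn with the aminomethyl group trans to the C7 substituent; this is without consequence, since C11 becomes trigonal in step 13.

**Step 1**
Reactants: 1 4-methylpent-3-en-1-ol
Product: 2 4-methoxybenzyl (PMB) ether of 1
Conditions: NaH, 4-methoxybenzyl chloride, Bu4NI (cat.), THF/DMF, 0 °C → rt
Reagents that add atoms: 4-methoxybenzyl chloride, COc1ccc(CCl)cc1
Why: Williamson etherification of a primary alkoxide with a benzylic chloride; no stereocentre is involved.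

**Step 2**
Reactants: 2 PMB ether
Product: 3 (2E)-5-[(4-methoxyphenyl)methoxy]-2-methylpent-2-en-1-ol
Conditions: SeO2 (0.5 equiv), t-BuOOH, salicylic acid (cat.), CH2Cl2, rt
Reagents that add atoms: tert-butyl hydroperoxide (oxygen passed on through SeO2), CC(C)(C)OO
Why: SeO2 allylic oxidation (ene reaction, then 2,3-shift) attacks the methyl group trans to the chain of a trisubstituted alkene, so the E allylic alcohol should form; this fixes the later C1=C10 geometry.

**Step 3**
Reactants: 3 allylic alcohol
Product: 4 1-({[(3E)-5-bromo-4-methylpent-3-en-1-yl]oxy}methyl)-4-methoxybenzene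
Conditions: CBr4, PPh3, CH2Cl2, 0 °C
Reagents that add atoms: tetrabromomethane, BrC(Br)(Br)Br
Why: Appel bromination of a primary allylic alcohol, an SN2 displacement on the alkoxyphosphonium ion without allylic shift, so the E geometry is kept.

**Step 4**
Reactants: 5 1,3-dithiane; 4 allylic bromide
Product: 7 2-{(2E)-5-[(4-methoxyphenyl)methoxy]-2-methylpent-2-en-1-yl}-1,3-dithiane, via 2-lithio-1,3-dithiane 6 (not isolated)
Conditions: n-BuLi, THF, −30 °C; then 4, −78 → −20 °C
Reagents that add atoms: none
Why: Corey–Seebach alkylation; the primary allylic bromide reacts by direct SN2, which puts the future C8 (as a masked carbonyl) next to C9.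

**Step 5**
Reactants: 8 (5S)-5-(hydroxymethyl)furan-2(5H)-one
Product: 9 (5S)-5-{[tert-butyl(diphenyl)silyl]oxymethyl}furan-2(5H)-one
Conditions: t-BuPh2SiCl, imidazole, CH2Cl2, 0 °C → rt
Reagents that add atoms: tert-butyl(chloro)diphenylsilane, CC(C)(C)[Si](Cl)(c1ccccc1)c1ccccc1
Why: silylation of the primary alcohol; the bulky silyloxymethyl group at C6 is the shielding element for step 6.

**Step 6**
Reactants: 7 dithiane; 9 silyl butenolide
Product: 12 (3R,4S,5S)-Mannich base lactone carrying the C8 dithiane, via lithiated dithiane 10 (not isolated), via lithium enolate 11 (not isolated)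
Conditions: t-BuLi, THF/HMPA (9:1), −78 °C; 9, −78 °C; then CH2=NMe2+ I−, −78 → 0 °C
Reagents that add atoms: N,N-dimethylmethyleneiminium iodide (Eschenmoser's salt), C=[N+](C)C.[I-]
Why: conjugate addition of a 2-lithio-1,3-dithiane to a butenolide (HMPA favours 1,4- over 1,2-addition) anti to the C6 substituent sets C7 and the trans lactone, and Mannich trapping of the enolate installs C13 as an amine-masked methylene.

**Step 7**
Reactants: 12 Mannich base dithiane
Product: 13 C8 ketone
Conditions: Hg(ClO4)2, CaCO3, THF/H2O (5:1), −10 → 0 °C, short contact; used at once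
Reagents that add atoms: water, O
Why: thiophilic mercury-assisted hydrolysis of the dithioacetal under carbonate buffering is fast and close to neutral, which should spare the β,γ-unsaturated ketone from conjugation and from β-elimination of the lactone oxygen.

**Step 8**
Reactants: 13 ketone
Product: 14 (8R) alcohol
Conditions: (S)-2-methyl-CBS-oxazaborolidine (0.5 equiv), catecholborane, CH2Cl2/toluene, −78 °C; MeOH, pH 7 buffer
Reagents that add atoms: none
Why: Corey–Bakshi–Shibata reduction; with the ring methine C7 as the large and the C9 methylene as the small group, the (S)-catalyst should deliver hydride to the face that gives 8R, and catecholborane at −78 °C is non-basic and does not hydroborate the alkene.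

**Step 9**
Reactants: 14 alcohol
Product: 15 C8 3-methylbutanoate (isovalerate)
Conditions: 3-methylbutanoic anhydride, pyridine, DMAP (cat.), CH2Cl2, 0 °C → rt
Reagents that add atoms: 3-methylbutanoic anhydride, CC(C)CC(=O)OC(=O)CC(C)C
Why: DMAP-catalysed acylation of the only free hydroxyl; prompt acylation also rules out migration of the lactone from O6 to O8.

**Step 10**
Reactants: 15 silyl ether
Product: 16 C5 primary alcohol
Conditions: Bu4NF, AcOH (1:1), THF, 0 °C → rt
Reagents that add atoms: none
Why: fluoride cleavage of the silyl ether; buffering with AcOH keeps the isovalerate and the lactone intact.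

**Step 11**
Reactants: 16 alcohol
Product: 17 C5 aldehyde
Conditions: Dess–Martin periodinane, pyridine, CH2Cl2, 0 °C; used crude
Reagents that add atoms: none
Why: Dess–Martin oxidation is mild enough for an α-acyloxy aldehyde whose C6–H is epimerizable.

**Step 12**
Reactants: 17 aldehyde
Product: 18 (Z)-C4 iodoalkene
Conditions: EtPPh3I, n-BuLi, THF, rt; I2, −78 °C; NaN(SiMe3)2, −78 → −20 °C; then 17, −78 °C
Reagents that add atoms: ethyltriphenylphosphonium iodide, CC[P+](c1ccccc1)(c1ccccc1)c1ccccc1.[I-]; iodine, II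
Why: Stork–Zhao olefination with the α-iodo ylide gives under kinetic control the Z iodoalkene (iodine cis to C6); the methylene is still masked, so the ylide meets no Michael acceptor.

**Step 13**
Reactants: 18 Mannich base
Product: 20 α-methylene lactone, via trimethylammonium iodide 19 (not isolated)
Conditions: MeI, MeOH/CH2Cl2, rt; evaporate; aq. NaHCO3, CH2Cl2, rt
Reagents that add atoms: none
Why: N-methylation and E1cB loss of trimethylamine unmask C11=C13; this is done only after C8 has ceased to be a ketone, so C7–H is not acidic enough for the double bond to move into the ring.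

**Step 14**
Reactants: 20 PMB ether
Product: 21 C3 primary alcohol
Conditions: DDQ, CH2Cl2/pH 7 buffer (10:1), 0 °C
Reagents that add atoms: none
Why: oxidative cleavage of the PMB ether by hydride abstraction; the iodoalkene, the methylene lactone and the ester are inert to DDQ.

**Step 15**
Reactants: 21 homoallylic alcohol
Product: 22 (1R,10R) epoxy alcohol
Conditions: D-fructose-derived Shi ketone (0.3 equiv), Oxone, K2CO3, Bu4NHSO4 (cat.), aq. Na2B4O7/Na2EDTA, MeCN/dimethoxymethane, 0 °C
Reagents that add atoms: potassium peroxymonosulfate (active part of Oxone), [K+].[O-]S(=O)(=O)OO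
Why: Shi epoxidation; the chiral dioxirane attacks the only electron-rich alkene (C1=C10) through the spiro transition state, which for an E-trisubstituted alkene and the D-fructose ketone should give the (R,R) oxirane, while the iodoalkene and the methylene lactone are too electron-poor to react.

**Step 16**
Reactants: 22 epoxy alcohol
Product: 23 β,γ-epoxy aldehyde
Conditions: Dess–Martin periodinane, pyridine, CH2Cl2, 0 °C; filtered and used at once
Reagents that add atoms: none
Why: buffered Dess–Martin oxidation avoids the acid and base that would open the oxirane by O3 attack at C10 or by β-elimination.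

**Step 17**
Reactants: 23 iodoalkenyl epoxy aldehyde
Product: 24 target
Conditions: CrCl2 (15 equiv), NiCl2 (0.2 equiv), degassed DMSO/THF, 0.002 M, slow addition of 23, rt; aq. sodium serinate work-up
Reagents that add atoms: none
Why: CrCl2 reduces NiCl2 to zerovalent nickel, which inserts into the C4–I bond with retention of the Z geometry; transmetalation to trivalent chromium gives an alkenylchromium that adds to the C3 aldehyde, and the chromium alkoxide is protonated on work-up (intramolecular Nozaki–Hiyama–Kishi reaction, whose closest precedent is the closure of nine- to twelve-membered carbocycles). The ten-membered ring C1–C10 closes in a 10-exo-trig mode, the C=O being exocyclic to the forming ring. C3 is the only new stereocentre: addition to the Si face gives 3R, the 1,3-anti product expected from a dipole-opposed arrangement of the C3=O and C1–O bonds under non-chelating chromium, with the solvated O–Cr unit on the outside of the ring. Chemoselectivity for the aldehyde over the lactone, the isovalerate, the oxirane and the C11=C13 acceptor rests on the carbonyl selectivity of alkenylchromium reagents and on a low NiCl2 loading, which disfavours insertion of alkenylnickel into C11=C13. Cyclization over oligomerization rests on high dilution and on the substrate: the trans-fused lactone holds C5 and C8 on adjacent carbons, the Z C4=C5 bond points C4 back along the chain, and the trans oxirane bends C9–C2 toward it.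

**Compound list**

1 | 4-methylpent-3-en-1-ol | CC(C)=CCCO | starting material
2 | 1-methoxy-4-{[(4-methylpent-3-en-1-yl)oxy]methyl}benzene | COc1ccc(COCCC=C(C)C)cc1 | intermediate
3 | (2E)-5-[(4-methoxyphenyl)methoxy]-2-methylpent-2-en-1-ol | COc1ccc(COCC/C=C(\C)CO)cc1 | intermediate
4 | 1-({[(3E)-5-bromo-4-methylpent-3-en-1-yl]oxy}methyl)-4-methoxybenzene | COc1ccc(COCC/C=C(\C)CBr)cc1 | intermediate
5 | 1,3-dithiane | C1CSCSC1 | starting material
6 | 2-lithio-1,3-dithiane | [Li]C1SCCCS1 | intermediate
7 | 2-{(2E)-5-[(4-methoxyphenyl)methoxy]-2-methylpent-2-en-1-yl}-1,3-dithiane | COc1ccc(COCC/C=C(\C)CC2SCCCS2)cc1 | intermediate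
8 | (5S)-5-(hydroxymethyl)furan-2(5H)-one | O=C1O[C@H](CO)C=C1 | starting material
9 | (5S)-5-{[tert-butyl(diphenyl)silyl]oxymethyl}furan-2(5H)-one | O=C1O[C@H](CO[Si](c2ccccc2)(c2ccccc2)C(C)(C)C)C=C1 | intermediate
10 | 2-lithio-2-{(2E)-5-[(4-methoxyphenyl)methoxy]-2-methylpent-2-en-1-yl}-1,3-dithiane | COc1ccc(COCC/C=C(\C)CC2([Li])SCCCS2)cc1 | intermediate
11 | lithium (4S,5S)-5-{[tert-butyl(diphenyl)silyl]oxymethyl}-4-(2-{(2E)-5-[(4-methoxyphenyl)methoxy]-2-methylpent-2-en-1-yl}-1,3-dithian-2-yl)-4,5-dihydrofuran-2-olate | [Li+].[O-]C1=C[C@H](C2(C/C(C)=C/CCOCc3ccc(OC)cc3)SCCCS2)[C@@H](CO[Si](c2ccccc2)(c2ccccc2)C(C)(C)C)O1 | intermediate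
12 | (3R,4S,5S)-5-{[tert-butyl(diphenyl)silyl]oxymethyl}-3-[(dimethylamino)methyl]-4-(2-{(2E)-5-[(4-methoxyphenyl)methoxy]-2-methylpent-2-en-1-yl}-1,3-dithian-2-yl)oxolan-2-one | O=C1O[C@H](CO[Si](c2ccccc2)(c2ccccc2)C(C)(C)C)[C@@H](C2(C/C(C)=C/CCOCc3ccc(OC)cc3)SCCCS2)[C@@H]1CN(C)C | intermediate
13 | (3R,4S,5S)-5-{[tert-butyl(diphenyl)silyl]oxymethyl}-3-[(dimethylamino)methyl]-4-{(3E)-6-[(4-methoxyphenyl)methoxy]-3-methylhex-3-enoyl}oxolan-2-one | O=C1O[C@H](CO[Si](c2ccccc2)(c2ccccc2)C(C)(C)C)[C@@H](C(=O)C/C(C)=C/CCOCc2ccc(OC)cc2)[C@@H]1CN(C)C | intermediate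
14 | (3R,4R,5S)-5-{[tert-butyl(diphenyl)silyl]oxymethyl}-3-[(dimethylamino)methyl]-4-{(1R,3E)-1-hydroxy-6-[(4-methoxyphenyl)methoxy]-3-methylhex-3-en-1-yl}oxolan-2-one | O=C1O[C@H](CO[Si](c2ccccc2)(c2ccccc2)C(C)(C)C)[C@@H]([C@H](O)C/C(C)=C/CCOCc2ccc(OC)cc2)[C@@H]1CN(C)C | intermediate
15 | (1R,3E)-1-[(2S,3R,4R)-2-{[tert-butyl(diphenyl)silyl]oxymethyl}-4-[(dimethylamino)methyl]-5-oxooxolan-3-yl]-6-[(4-methoxyphenyl)methoxy]-3-methylhex-3-en-1-yl 3-methylbutanoate | O=C1O[C@H](CO[Si](c2ccccc2)(c2ccccc2)C(C)(C)C)[C@@H]([C@H](OC(=O)CC(C)C)C/C(C)=C/CCOCc2ccc(OC)cc2)[C@@H]1CN(C)C | intermediate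
16 | (1R,3E)-1-[(2S,3R,4R)-4-[(dimethylamino)methyl]-2-(hydroxymethyl)-5-oxooxolan-3-yl]-6-[(4-methoxyphenyl)methoxy]-3-methylhex-3-en-1-yl 3-methylbutanoate | O=C1O[C@H](CO)[C@@H]([C@H](OC(=O)CC(C)C)C/C(C)=C/CCOCc2ccc(OC)cc2)[C@@H]1CN(C)C | intermediate
17 | (1R,3E)-1-[(2S,3R,4R)-4-[(dimethylamino)methyl]-2-formyl-5-oxooxolan-3-yl]-6-[(4-methoxyphenyl)methoxy]-3-methylhex-3-en-1-yl 3-methylbutanoate | O=C1O[C@H](C=O)[C@@H]([C@H](OC(=O)CC(C)C)C/C(C)=C/CCOCc2ccc(OC)cc2)[C@@H]1CN(C)C | intermediate
18 | (1R,3E)-1-[(2S,3R,4R)-4-[(dimethylamino)methyl]-2-[(1Z)-2-iodoprop-1-en-1-yl]-5-oxooxolan-3-yl]-6-[(4-methoxyphenyl)methoxy]-3-methylhex-3-en-1-yl 3-methylbutanoate | O=C1O[C@H](/C=C(/C)I)[C@@H]([C@H](OC(=O)CC(C)C)C/C(C)=C/CCOCc2ccc(OC)cc2)[C@@H]1CN(C)C | intermediate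
19 | {(3R,4R,5S)-5-[(1Z)-2-iodoprop-1-en-1-yl]-4-[(1R,3E)-6-[(4-methoxyphenyl)methoxy]-3-methyl-1-(3-methylbutanoyloxy)hex-3-en-1-yl]-2-oxooxolan-3-yl}methyl(trimethyl)ammonium iodide | O=C1O[C@H](/C=C(/C)I)[C@@H]([C@H](OC(=O)CC(C)C)C/C(C)=C/CCOCc2ccc(OC)cc2)[C@@H]1C[N+](C)(C)C.[I-] | intermediate
20 | (1R,3E)-1-[(2S,3R)-2-[(1Z)-2-iodoprop-1-en-1-yl]-4-methylidene-5-oxooxolan-3-yl]-6-[(4-methoxyphenyl)methoxy]-3-methylhex-3-en-1-yl 3-methylbutanoate | C=C1C(=O)O[C@H](/C=C(/C)I)[C@H]1[C@H](OC(=O)CC(C)C)C/C(C)=C/CCOCc1ccc(OC)cc1 | intermediate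
21 | (1R,3E)-6-hydroxy-1-[(2S,3R)-2-[(1Z)-2-iodoprop-1-en-1-yl]-4-methylidene-5-oxooxolan-3-yl]-3-methylhex-3-en-1-yl 3-methylbutanoate | C=C1C(=O)O[C@H](/C=C(/C)I)[C@H]1[C@H](OC(=O)CC(C)C)C/C(C)=C/CCO | intermediate
22 | (1R)-2-[(2R,3R)-3-(2-hydroxyethyl)-2-methyloxiran-2-yl]-1-[(2S,3R)-2-[(1Z)-2-iodoprop-1-en-1-yl]-4-methylidene-5-oxooxolan-3-yl]ethyl 3-methylbutanoate | C=C1C(=O)O[C@H](/C=C(/C)I)[C@H]1[C@H](OC(=O)CC(C)C)C[C@@]1(C)O[C@@H]1CCO | intermediate
23 | (1R)-1-[(2S,3R)-2-[(1Z)-2-iodoprop-1-en-1-yl]-4-methylidene-5-oxooxolan-3-yl]-2-[(2R,3R)-2-methyl-3-(2-oxoethyl)oxiran-2-yl]ethyl 3-methylbutanoate | C=C1C(=O)O[C@H](/C=C(/C)I)[C@H]1[C@H](OC(=O)CC(C)C)C[C@@]1(C)O[C@@H]1CC=O | intermediate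
24 | (1R,3R,4Z,6R,7R,8R,10R)-1,10-epoxy-3-hydroxy-8-(3-methylbutanoyloxy)germacra-4,11(13)-dien-12,6-olide (CNP0300193.1) | C=C1C(=O)O[C@@H]2/C=C(/C)[C@H](O)C[C@H]3O[C@]3(C)C[C@@H](OC(=O)CC(C)C)[C@@H]12 | target

**Step count**

Total: 17 steps. Longest linear sequence: 16 steps (steps 1–4 and 6–17); step 5 is the only side step.

**Steps most likely to fail**

Step 17 (ring closure). The alkenylchromium may add to the wrong face of the aldehyde, because the conformation of the forming ten-membered ring can override the 1,3-induction from C1. The fallback sets out from 23: the same closure is run and the C3 epimer, (3S)-epi-24 F1, is taken on. Oxidation with Dess–Martin periodinane and pyridine gives the ring enone, 3-oxo compound F2. Reduction with (S)-2-methyl-CBS-oxazaborolidine and catecholborane at −78 °C, in which the alkenyl carbon C4 is the large group, should give the 3R alcohol and so come back to 24. C3 is then set by reagent-controlled reduction instead of by the C–C bond formation.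

Step 16 (epoxy aldehyde). Opening of the oxirane by β-elimination from the enol form of the aldehyde, or by attack of O3 at C10, may consume the material before or during the ring closure. The fallback sets out from 21 and moves the epoxidation behind the ring closure. Dess–Martin oxidation of 21 gives the β,γ-unsaturated aldehyde F3. The CrCl2/NiCl2 closure under the conditions of step 17 gives the ring diene, 1,10-deoxy-24 F4. Epoxidation of F4 with the D-fructose-derived ketone and Oxone should then attack C1=C10, the only electron-rich alkene, from its outer face, and come back to 24.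

Step 8 (C8 reduction). Facial discrimination may be poor, since the oxazaborolidine has to tell a ring methine (C7) from an allylic methylene (C9), and the side-chain amine may bind boron. The fallback sets out from 13: reduction without a chiral reagent (NaBH4, CeCl3, MeOH, −78 °C) and separation of the epimers. The 8R alcohol 14 goes on as before. The 8S alcohol, 8-epi-14 F5, is esterified with inversion under Mitsunobu conditions (3-methylbutanoic acid, PPh3, diisopropyl azodicarboxylate, toluene, 0 °C → rt), so that both epimers arrive at 15.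

**Further compounds**

F1 | step 17 | (3S)-epimer of 24 | C=C1C(=O)O[C@@H]2/C=C(/C)[C@@H](O)C[C@H]3O[C@]3(C)C[C@@H](OC(=O)CC(C)C)[C@@H]12
F2 | step 17 | 3-oxo analogue of 24 (ring enone) | C=C1C(=O)O[C@@H]2/C=C(/C)C(=O)C[C@H]3O[C@]3(C)C[C@@H](OC(=O)CC(C)C)[C@@H]12
F3 | step 16 | (1R,3E)-1-[(2S,3R)-2-[(1Z)-2-iodoprop-1-en-1-yl]-4-methylidene-5-oxooxolan-3-yl]-3-methyl-6-oxohex-3-en-1-yl 3-methylbutanoate | C=C1C(=O)O[C@H](/C=C(/C)I)[C@H]1[C@H](OC(=O)CC(C)C)C/C(C)=C/CC=O
F4 | step 16 | 1,10-deoxy analogue of 24 (1(10)E,4Z ring diene) | C=C1C(=O)O[C@@H]2/C=C(/C)[C@H](O)C/C=C(\C)C[C@@H](OC(=O)CC(C)C)[C@@H]12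
F5 | step 8 | (8S)-epimer of 14 | O=C1O[C@H](CO[Si](c2ccccc2)(c2ccccc2)C(C)(C)C)[C@@H]([C@@H](O)C/C(C)=C/CCOCc2ccc(OC)cc2)[C@@H]1CN(C)C
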